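**Plan**

1. Locants used below: carbocycle C1 (C=O), C2, C3, C4 (epoxide C, CH3 = C15), C5 (epoxide CH), C6 (lactone O–CH), C7 (spiro C), C8 (CH–O-methacryloyl), C9, C10 (C–CH3, ether O to C7); lactone C11 (=C13H2), C12 (C=O).
2. Retrosynthetic cuts, in order: C3–C4 (ring closure, last C–C bond), C4–C5 with the epoxide oxygen (Darzens), the C7–O ether bond (epoxide opening), C7–C11 (Stille), C8–C9 (acetylide/epoxide union). Both acrylate units travel as dimethylamine adducts.
3. Forward: fragment C5–C8 (from D-glyceraldehyde) and fragment C9–C10–C1–C3 (from methacrolein) are joined; then the γ-lactone, the spiro tetrahydrofuran, the C4–C5 epoxide and last the ten-membered ring are formed.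
4. Feature that allows the key event: the C1 ketone and the C4 epoxide oxygen stand 1,4 across C3–C4, so C3 (β-carbon of a C1 vinyl ketone) and C4 (a fully substituted epoxide carbon, the α-carbon of a glycidic acid) are both acceptor carbons. Loss of CO2 turns C4 into a radical, and the cis-2,5-disubstituted C7–O–C10 tetrahydrofuran of the 11-oxabicyclo[6.2.1]undecane core holds the two ends together.
5. Stereochemistry: C6 from the chiral pool; C10 from a Sharpless kinetic resolution; C7 and C8 relayed from C6 (face-selective epoxidation of an E-alkylidene lactone, inversion at C7); C5 by Felkin–Anh control in the Darzens step; C4 by ring strain in the key step.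

Key step: step 19

Remark: compounds 17–19 and 24–30 are mixtures of epimers at the two amine-bearing CH centres (25–28 also at C4); this is without consequence because these centres are fixed or removed in steps 19 and 20.

**Route**

Step 1
Reactants: 1 (R)-2,2-dimethyl-1,3-dioxolane-4-carbaldehyde (D-glyceraldehyde acetonide)
Product: 2 (S)-4-ethynyl-2,2-dimethyl-1,3-dioxolane
Conditions: CH3C(O)C(N2)P(O)(OMe)2, K2CO3, MeOH, 0 °C to rt
Reagents that add atoms: dimethyl (1-diazo-2-oxopropyl)phosphonate, CC(=O)C(=[N+]=[N-])P(=O)(OC)OC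
Why: Ohira–Bestmann (Seyferth–Gilbert) homologation should turn the aldehyde into the terminal alkyne (future C7≡C8) without touching the C6 stereocentre, which comes from the chiral pool.

Step 2
Reactants: 3 methacrolein
Product: 4 rac-2-methylpenta-1,4-dien-3-ol
Conditions: CH2=CHMgBr, THF, −78 °C; H2O work-up
Reagents that add atoms: vinylmagnesium bromide, C=C[Mg]Br
Why: Grignard 1,2-addition to the enal should give the bis-allylic alcohol that holds C9, C10, C14, C1, C2 and C3.

Step 3
Reactants: 4 rac-2-methylpenta-1,4-dien-3-ol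
Product: 5 (S)-1-[(R)-2-methyloxiran-2-yl]prop-2-en-1-ol
Conditions: Ti(OiPr)4, L-(+)-diisopropyl tartrate, t-BuOOH (0.55 equiv), 4 Å MS, CH2Cl2, −20 °C
Reagents that add atoms: tert-butyl hydroperoxide, CC(C)(C)OO
Why: Sharpless kinetic resolution: with L-(+)-tartrate the (S)-alcohol should be epoxidised fast at its 1,1-disubstituted olefin to the erythro (R)-epoxide, which sets C10, while the (R)-alcohol stays behind (at most half of the material is used).

Step 4
Reactants: 5 (S)-1-[(R)-2-methyloxiran-2-yl]prop-2-en-1-ol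
Product: 6 triisopropylsilyl ether of 5
Conditions: TIPSOTf, 2,6-lutidine, CH2Cl2, −78 to 0 °C
Reagents that add atoms: triisopropylsilyl triflate, CC(C)[Si](C(C)C)(C(C)C)OS(=O)(=O)C(F)(F)F
Why: Silylation blocks the C1 hydroxyl (no Payne rearrangement in step 5) with a group that outlasts acid, HF·pyridine and enolates.

Step 5
Reactants: 2 (S)-4-ethynyl-2,2-dimethyl-1,3-dioxolane; 6 triisopropylsilyl ether of 5
Product: 8 C8–C9 coupled alkynyl tertiary alcohol, via lithium acetylide 7 (not isolated)
Conditions: n-BuLi, THF, −78 °C; BF3·OEt2, then 6, −78 °C; H2O work-up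
Reagents that add atoms: none
Why: BF3-promoted opening of the 2,2-disubstituted epoxide at its CH2 terminus by the lithium acetylide should form C8–C9 and free the tertiary C10 hydroxyl without touching a stereocentre.

Step 6
Reactants: 8 C8–C9 coupled alkynyl tertiary alcohol
Product: 9 C5,C6,C10-triol
Conditions: AcOH/H2O 4:1, 40 °C
Reagents that add atoms: none
Why: Acetal hydrolysis frees the propargylic C6 hydroxyl needed as directing group and lactone oxygen; the TIPS ether and the tertiary alcohol should survive.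

Step 7
Reactants: 9 C5,C6,C10-triol
Product: 10 C5-O-TBS ether
Conditions: TBSCl, imidazole, CH2Cl2, 0 °C
Reagents that add atoms: tert-butyldimethylsilyl chloride, CC(C)(C)[Si](C)(C)Cl
Why: The primary hydroxyl is silylated selectively, so it cannot later open the C7–C8 epoxide or be acylated.

Step 8
Reactants: 10 C5-O-TBS ether
Product: 11 (Z)-C7-tributylstannyl allylic alcohol (Sn cis to C9)
Conditions: Bu3SnH, [Cp*RuCl]4 (cat.), CH2Cl2, rt
Reagents that add atoms: tributyltin hydride, CCCC[SnH](CCCC)CCCC
Why: Hydroxyl-directed ruthenium-catalysed trans-hydrostannation: the propargylic C6–OH should steer tin to the proximal carbon C7 and hydrogen adds trans at C8, which fixes the olefin geometry that later becomes the C8 configuration.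

Step 9
Reactants: 11 (Z)-C7-tributylstannyl allylic alcohol
Product: 13 (E)-alkylidene α-methylene-γ-lactone, via hydroxy dienoate 12 (not isolated)
Conditions: methyl 2-bromoacrylate, Pd(PPh3)4 (5 mol %), Cu(O2C-C4H3S) (copper thiophene-2-carboxylate), DMF, rt; then CSA (cat.), CH2Cl2, rt
Reagents that add atoms: methyl 2-bromoacrylate, C=C(Br)C(=O)OC
Why: Stille coupling with retention of olefin geometry should install C11, C12 and C13 as an acrylate, and the C6 hydroxyl then lactonises onto the ester.

Step 10
Reactants: 13 (E)-alkylidene α-methylene-γ-lactone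
Product: 15 spiro tetrahydrofuran lactone with free C8–OH, via spiro epoxide 14 (not isolated)
Conditions: mCPBA, NaHCO3, CH2Cl2, 0 °C; then CSA (cat.), 0 °C to rt
Reagents that add atoms: 3-chloroperbenzoic acid, OOC(=O)c1cccc(Cl)c1
Why: Prilezhaev epoxidation of the electron-rich exocyclic trisubstituted olefin anti to the C6 CH2OTBS group, then acid-mediated endo opening of the spiro epoxide by the tertiary C10 hydroxyl at the allylic, tertiary C7 with inversion, should set C7 and C8 from C6 and the E geometry.

Step 11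
Reactants: 15 spiro tetrahydrofuran lactone with free C8–OH
Product: 16 C8 methacrylate
Conditions: methacrylic anhydride, Et3N, DMAP (cat.), CH2Cl2, rt
Reagents that add atoms: methacrylic anhydride, C=C(C)C(=O)OC(=O)C(C)=C
Why: DMAP-catalysed acylation of the only free hydroxyl puts the ester side chain in place early.

Step 12
Reactants: 16 C8 methacrylate
Product: 17 bis(dimethylamine) adduct
Conditions: Me2NH (excess), THF/MeOH, rt to 40 °C
Reagents that add atoms: dimethylamine, CNC
Why: Double aza-Michael addition masks the α-methylene lactone and the methacrylate as β-dimethylamino esters that are inert to enolates and fluoride; the new CH centres form as mixtures.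

Step 13
Reactants: 17 bis(dimethylamine) adduct
Product: 18 C5 primary alcohol
Conditions: HF·pyridine, pyridine, THF, 0 °C
Reagents that add atoms: none
Why: The primary TBS ether should be cleaved selectively; the hindered secondary TIPS ether stays.

Step 14
Reactants: 18 C5 primary alcohol
Product: 19 C5 aldehyde
Conditions: SO3·pyridine, DMSO, i-Pr2NEt, CH2Cl2, 0 °C
Reagents that add atoms: none
Why: Parikh–Doering oxidation should give the α-oxygenated aldehyde without over-oxidation and tolerates the tertiary amines.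

Step 15
Reactants: 20 2-bromopropanoyl bromide; 21 2-(trimethylsilyl)ethanol
Product: 22 2-(trimethylsilyl)ethyl 2-bromopropanoate
Conditions: pyridine, CH2Cl2, 0 °C
Reagents that add atoms: none
Why: Acylation of the alcohol by the acid bromide gives the Darzens partner with a fluoride-labile ester.

Step 16
Reactants: 19 C5 aldehyde; 22 2-(trimethylsilyl)ethyl 2-bromopropanoate
Product: 25 glycidic ester (C4–C5 epoxide), via lithium enolate 23 (not isolated), via lithium bromohydrin alkoxide 24 (not isolated)
Conditions: LiHMDS, THF, −78 to 0 °C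
Reagents that add atoms: none
Why: Darzens condensation: the enolate should add under Felkin–Anh control (anti to the C6–O bond, past H6 and not past quaternary C7), which sets C5 with the C5–O/C6–O relationship of 31, and the alkoxide then displaces bromide; both C4 epimers are used.

Step 17
Reactants: 25 glycidic ester
Product: 26 hydroxy glycidic acid
Conditions: Bu4NF, THF, 0 °C to rt; H2O work-up
Reagents that add atoms: none
Why: Fluoride should cleave the 2-(trimethylsilyl)ethyl ester by β-elimination and the TIPS ether in one operation, leaving the glycidate as its carboxylate.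

Step 18
Reactants: 26 hydroxy glycidic acid
Product: 27 vinyl ketone glycidic acid
Conditions: MnO2, CH2Cl2, rt
Reagents that add atoms: none
Why: Neutral oxidation of the allylic alcohol gives the C1 vinyl ketone acceptor only now, after all basic and nucleophilic steps, and leaves amines, epoxide and carboxylate alone.

Step 19
Reactants: 27 vinyl ketone glycidic acid
Product: 29 ten-membered epoxy ketone (bis-amine adduct of the target), via N-acyloxyphthalimide 28 (not isolated)
Conditions: N-hydroxyphthalimide, i-PrN=C=N-i-Pr, DMAP (cat.), CH2Cl2, rt; then Zn, Ni(ClO4)2·6H2O (20 mol %), LiCl, MeCN, 2 mM, rt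
Reagents that add atoms: none
Why: Proposed new method: the acid is converted in the flask into the redox-active ester 28, single-electron reduction (Ni/Zn) releases CO2 and phthalimide anion and leaves the C4 oxiranyl σ-radical, which adds to the terminal carbon C3 of the C1 vinyl ketone; the α-keto radical is then reduced to the zinc enolate and protonated, so the ketone is delivered directly, the closest known reactions being the Ni/Zn decarboxylative Giese addition of such esters to enones, exo cyclisations of oxiranyl radicals made from glycidic acid derivatives and decarboxylative radical macrocyclisations onto acrylamides. The ring closed is the ten-membered carbocycle C1–C10, a 9-endo-trig closure when counted through the ether oxygen (10-endo through C8–C9), which completes the 11-oxabicyclo[6.2.1]undecane core. The only new stereocentre is C4: the methyl-substituted oxiranyl radical should invert faster than it cyclises, so both C4 epimers of 27 converge, and only the invertomer that bonds cis to C6 can close because a trans-fused epoxide in the bridged nine-membered ring is too strained; C5 is not touched. The step needs ring closure to beat hydrogen abstraction and reduction of the radical: the cis-2,5 arms of the tetrahydrofuran and the s-cis vinyl ketone hold C3 near C4, MeCN offers no weak C–H bond, high dilution stops oligomerisation and the two acrylate units are absent as their amine adducts.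

Step 20
Reactants: 29 ten-membered epoxy ketone
Product: 31 CNP0241021.1 (target), via bis(trimethylammonium) diiodide 30 (not isolated)
Conditions: MeI (excess), MeCN, rt; then NaHCO3 (aq), EtOAc, rt
Reagents that add atoms: none
Why: Exhaustive N-methylation and E1cB (Hofmann-type) loss of trimethylamine from both β-ammonio esters should regenerate the α-methylene lactone and the methacrylate; epoxide and ketone are inert.

**Compound list**

1 | (R)-2,2-dimethyl-1,3-dioxolane-4-carbaldehyde | O=C[C@H]1COC(C)(C)O1 | starting material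
2 | (S)-4-ethynyl-2,2-dimethyl-1,3-dioxolane | C#C[C@H]1COC(C)(C)O1 | intermediate
3 | methacrolein | C=C(C)C=O | starting material
4 | rac-2-methylpenta-1,4-dien-3-ol | C=CC(O)C(C)=C | intermediate
5 | (S)-1-[(R)-2-methyloxiran-2-yl]prop-2-en-1-ol | C=C[C@H](O)[C@@]1(C)CO1 | intermediate
6 | triisopropylsilyl ether of 5 | C=C[C@H](O[Si](C(C)C)(C(C)C)C(C)C)[C@@]1(C)CO1 | intermediate
7 | lithium acetylide of 2 | [Li]C#C[C@H]1COC(C)(C)O1 | intermediate
8 | (3S,4R)-7-[(4S)-2,2-dimethyl-1,3-dioxolan-4-yl]-4-methyl-3-(triisopropylsilyloxy)hept-1-en-6-yn-4-ol | C=C[C@H](O[Si](C(C)C)(C(C)C)C(C)C)[C@](C)(O)CC#C[C@H]1COC(C)(C)O1 | intermediate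
9 | (2S,6R,7S)-6-methyl-7-(triisopropylsilyloxy)non-8-en-3-yne-1,2,6-triol | C=C[C@H](O[Si](C(C)C)(C(C)C)C(C)C)[C@](C)(O)CC#C[C@H](O)CO | intermediate
10 | 1-O-tert-butyldimethylsilyl ether of 9 (C5–OTBS) | C=C[C@H](O[Si](C(C)C)(C(C)C)C(C)C)[C@](C)(O)CC#C[C@H](O)CO[Si](C)(C)C(C)(C)C | intermediate
11 | (Z)-C7-tributylstannyl C7=C8 alkene of 10 (Sn cis to C9; C1, C6, C10 as in 10) | C=C[C@H](O[Si](C(C)C)(C(C)C)C(C)C)[C@](C)(O)C/C=C(\[Sn](CCCC)(CCCC)CCCC)[C@H](O)CO[Si](C)(C)C(C)(C)C | intermediate
12 | methyl 2-methylidene ester from Stille coupling at C7 (C11 cis to C9), C6–OH free | C=C[C@H](O[Si](C(C)C)(C(C)C)C(C)C)[C@](C)(O)C/C=C(\C(=C)C(=O)OC)[C@H](O)CO[Si](C)(C)C(C)(C)C | intermediate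
13 | (E)-C7=C8 alkylidene α-methylene-γ-lactone (lactone O on C6) | C=C[C@H](O[Si](C(C)C)(C(C)C)C(C)C)[C@](C)(O)C/C=C1\C(=C)C(=O)O[C@@H]1CO[Si](C)(C)C(C)(C)C | intermediate
14 | C7–C8 spiro epoxide of 13 (epoxide O trans to the C6 CH2OTBS group) | C=C[C@H](O[Si](C(C)C)(C(C)C)C(C)C)[C@](C)(O)C[C@@H]1O[C@]12C(=C)C(=O)O[C@@H]2CO[Si](C)(C)C(C)(C)C | intermediate
15 | spiro tetrahydrofuran α-methylene lactone, C8–OH, C5–OTBS, C1–OTIPS allyl carbinol (C6, C7, C8, C10 as in 31) | O[C@H]1C[C@@]([C@@H](O[Si](C(C)C)(C(C)C)C(C)C)C=C)(C)O[C@@]13C(=C)C(=O)O[C@@H]3CO[Si](C)(C)C(C)(C)C | intermediate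
16 | C8 methacrylate of 15 | C=C(C)C(=O)O[C@H]1C[C@@]([C@@H](O[Si](C(C)C)(C(C)C)C(C)C)C=C)(C)O[C@@]13C(=C)C(=O)O[C@@H]3CO[Si](C)(C)C(C)(C)C | intermediate
17 | bis(dimethylamine) adduct of 16 (C11–CH2NMe2 lactone, 3-(dimethylamino)-2-methylpropanoate at C8) | CN(C)CC(C)C(=O)O[C@H]1C[C@@]([C@@H](O[Si](C(C)C)(C(C)C)C(C)C)C=C)(C)O[C@@]13C(CN(C)C)C(=O)O[C@@H]3CO[Si](C)(C)C(C)(C)C | intermediate
18 | C5 primary alcohol from 17 | CN(C)CC(C)C(=O)O[C@H]1C[C@@]([C@@H](O[Si](C(C)C)(C(C)C)C(C)C)C=C)(C)O[C@@]13C(CN(C)C)C(=O)O[C@@H]3CO | intermediate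
19 | C5 aldehyde | CN(C)CC(C)C(=O)O[C@H]1C[C@@]([C@@H](O[Si](C(C)C)(C(C)C)C(C)C)C=C)(C)O[C@@]13C(CN(C)C)C(=O)O[C@@H]3C=O | intermediate
20 | 2-bromopropanoyl bromide | CC(Br)C(=O)Br | starting material
21 | 2-(trimethylsilyl)ethanol | C[Si](C)(C)CCO | starting material
22 | 2-(trimethylsilyl)ethyl 2-bromopropanoate (racemic) | CC(Br)C(=O)OCC[Si](C)(C)C | intermediate
23 | lithium enolate of 22 | CC(Br)=C(O[Li])OCC[Si](C)(C)C | intermediate
24 | lithium alkoxide of the C5 bromohydrin (aldol adduct; C5–O anti to C6–O) | CN(C)CC(C)C(=O)O[C@H]1C[C@@]([C@@H](O[Si](C(C)C)(C(C)C)C(C)C)C=C)(C)O[C@@]13C(CN(C)C)C(=O)O[C@@H]3[C@H](O[Li])C(C)(Br)C(=O)OCC[Si](C)(C)C | intermediate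
25 | 2-(trimethylsilyl)ethyl glycidate (C4–C5 epoxide, C4 bearing CH3 and CO2R; C5 as in 31) | CN(C)CC(C)C(=O)O[C@H]1C[C@@]([C@@H](O[Si](C(C)C)(C(C)C)C(C)C)C=C)(C)O[C@@]13C(CN(C)C)C(=O)O[C@@H]3[C@@H]1OC1(C)C(=O)OCC[Si](C)(C)C | intermediate
26 | glycidic acid with free C1 allylic alcohol | CN(C)CC(C)C(=O)O[C@H]1C[C@@]([C@@H](O)C=C)(C)O[C@@]13C(CN(C)C)C(=O)O[C@@H]3[C@@H]1OC1(C)C(=O)O | intermediate
27 | glycidic acid with C1 vinyl ketone | CN(C)CC(C)C(=O)O[C@H]1C[C@@](C(=O)C=C)(C)O[C@@]13C(CN(C)C)C(=O)O[C@@H]3[C@@H]1OC1(C)C(=O)O | intermediate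
28 | N-acyloxyphthalimide (redox-active ester) of 27 | CN(C)CC(C)C(=O)O[C@H]1C[C@@](C(=O)C=C)(C)O[C@@]13C(CN(C)C)C(=O)O[C@@H]3[C@@H]1OC1(C)C(=O)ON1C(=O)c2ccccc2C1=O | intermediate
29 | ten-membered 1-oxo-4,5-epoxide, bis(dimethylamine) adduct of 31 (4R,5S,6R,7S,8S,10R) | CN(C)CC(C)C(=O)O[C@H]1C[C@@]2(C)O[C@@]13C(CN(C)C)C(=O)O[C@@H]3[C@@H]1O[C@]1(C)CCC2=O | intermediate
30 | bis(trimethylammonium) diiodide of 29 | C[N+](C)(C)CC(C)C(=O)O[C@H]1C[C@@]2(C)O[C@@]13C(C[N+](C)(C)C)C(=O)O[C@@H]3[C@@H]1O[C@]1(C)CCC2=O.[I-].[I-] | intermediate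
31 | CNP0241021.1, (4R,5S,6R,7S,8S,10R) in the locants above | C=C(C)C(=O)O[C@H]1C[C@@]2(C)O[C@@]13C(=C)C(=O)O[C@@H]3[C@@H]1O[C@]1(C)CCC2=O | target

**Step count and risks**

Total step count: 20. Longest linear sequence: 18 steps (steps 2–14, then 16–20; steps 1 and 15 are side branches).

The three steps most likely to fail:

Step 19 (proposed new method). The oxiranyl σ-radical may be quenched before the strained closure, by hydrogen abstraction from the medium, by 1,5-hydrogen transfer from C8–H or by over-reduction, or it may oligomerise. The fallback uses known chemistry, a B-alkyl Suzuki–Miyaura macrocyclisation followed by epoxide formation through a bromohydrin. It sets out from aldehyde 19 and comes back to the route at compound 29. Stork–Zhao olefination of 19 (EtPPh3I, n-BuLi, I2, then NaHMDS, THF, −78 °C) should give the (Z)-2-iodopropenyl compound F1, in which iodine is cis to C6. Hydroboration of its terminal vinyl group with 9-BBN-H gives the B-alkyl borane F2, which is closed without isolation (Pd(dppf)Cl2, AsPh3, Cs2CO3, DMF/THF/H2O, high dilution) to the ten-membered (Z)-olefin with C1–OTIPS F3. Bu4NF gives the C1 alcohol F4 and Dess–Martin periodinane the ketone F5. Hydroxybromination of the trisubstituted olefin (NBS, aqueous acetone, amines as trifluoroacetate salts) gives the bromohydrin F6, and K2CO3 closes the epoxide to 29. The bromohydrin route is chosen because, with H6 eclipsing the olefin, an electrophile should approach anti to C7; water then enters at tertiary C4 from the other face and closure with inversion at C5 puts the oxygen syn to C7 as in 31, whereas direct peracid epoxidation would be expected on the wrong face.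

Step 10. Facial selectivity of the peracid on the exocyclic olefin may be poor, the acrylate-conjugated spiro epoxide may ionise at C7 (loss of stereospecificity or a 1,2-shift), and the cross-conjugated dienyl lactone 13 may dimerise by Diels–Alder reaction before it is oxidised. The fallback changes the order so that the acrylate is masked first; it sets out from 13 and comes back at compound 17. Me2NH adds to 13 to give the α-(dimethylaminomethyl) alkylidene lactone F7, whose olefin is now isolated. Epoxidation of its trifluoroacetate salt with mCPBA gives the spiro epoxide F8, and CSA-mediated opening by the C10 hydroxyl gives the spiro tetrahydrofuran alcohol F9. Methacrylic anhydride/DMAP then gives the methacrylate F10, and a second Me2NH addition gives 17.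

Step 16. The α-oxygenated aldehyde may epimerise at C6 or eliminate under lithium amide and enolate conditions, and the facial selectivity of the lithium aldol step may be low. The fallback replaces the one-pot Darzens reaction by an open-transition-state Mukaiyama aldol and a separate ring closure; it sets out from 19 and 22 and comes back at compound 25. Ester 22 is converted (LDA, Me3SiCl, THF, −78 °C) into the silyl ketene acetal F11. BF3·OEt2-promoted addition of F11 to 19 in CH2Cl2 at −78 °C should give the Felkin bromohydrin F12 without base, and DBU closes it to 25.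

**Further compounds**

F1 | step 19 | (Z)-2-iodoprop-1-enyl compound from aldehyde 19 (I cis to C6) | CN(C)CC(C)C(=O)O[C@H]1C[C@@]([C@@H](O[Si](C(C)C)(C(C)C)C(C)C)C=C)(C)O[C@@]13C(CN(C)C)C(=O)O[C@@H]3/C=C(/C)I
F2 | step 19 | B-alkyl-9-borabicyclo[3.3.1]nonane from hydroboration of the vinyl group of F1 | CN(C)CC(C)C(=O)O[C@H]1C[C@@]([C@@H](O[Si](C(C)C)(C(C)C)C(C)C)CCB2C4CCCC2CCC4)(C)O[C@@]13C(CN(C)C)C(=O)O[C@@H]3/C=C(/C)I
F3 | step 19 | ten-membered (Z)-C4=C5 olefin with C1–OTIPS | CN(C)CC(C)C(=O)O[C@H]1C[C@@]2(C)O[C@@]13C(CN(C)C)C(=O)O[C@@H]3/C=C(C)\CC[C@@H]2O[Si](C(C)C)(C(C)C)C(C)C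
F4 | step 19 | ten-membered (Z)-olefin with C1–OH | CN(C)CC(C)C(=O)O[C@H]1C[C@@]2(C)O[C@@]13C(CN(C)C)C(=O)O[C@@H]3/C=C(C)\CC[C@@H]2O
F5 | step 19 | ten-membered (Z)-olefin C1 ketone (4,5-deoxy analogue of 29) | CN(C)CC(C)C(=O)O[C@H]1C[C@@]2(C)O[C@@]13C(CN(C)C)C(=O)O[C@@H]3/C=C(C)\CCC2=O
F6 | step 19 | C5-bromo C4-hydroxy bromohydrin of F5 | CN(C)CC(C)C(=O)O[C@H]1C[C@@]2(C)O[C@@]13C(CN(C)C)C(=O)O[C@@H]3[C@@H](Br)[C@@](O)(C)CCC2=O
F7 | step 10 | dimethylamine adduct of dienyl lactone 13 | C=C[C@H](O[Si](C(C)C)(C(C)C)C(C)C)[C@](C)(O)C/C=C1\C(CN(C)C)C(=O)O[C@@H]1CO[Si](C)(C)C(C)(C)C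
F8 | step 10 | C7–C8 spiro epoxide of F7 | C=C[C@H](O[Si](C(C)C)(C(C)C)C(C)C)[C@](C)(O)C[C@@H]1O[C@]12C(CN(C)C)C(=O)O[C@@H]2CO[Si](C)(C)C(C)(C)C
F9 | step 10 | spiro tetrahydrofuran lactone with C11–CH2NMe2 and free C8–OH | O[C@H]1C[C@@]([C@@H](O[Si](C(C)C)(C(C)C)C(C)C)C=C)(C)O[C@@]13C(CN(C)C)C(=O)O[C@@H]3CO[Si](C)(C)C(C)(C)C
F10 | step 10 | C8 methacrylate of F9 | C=C(C)C(=O)O[C@H]1C[C@@]([C@@H](O[Si](C(C)C)(C(C)C)C(C)C)C=C)(C)O[C@@]13C(CN(C)C)C(=O)O[C@@H]3CO[Si](C)(C)C(C)(C)C
F11 | step 16 | trimethylsilyl ketene acetal of 22 | CC(Br)=C(O[Si](C)(C)C)OCC[Si](C)(C)C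
F12 | step 16 | C5 bromohydrin ester (neutral form of 24) | CN(C)CC(C)C(=O)O[C@H]1C[C@@]([C@@H](O[Si](C(C)C)(C(C)C)C(C)C)C=C)(C)O[C@@]13C(CN(C)C)C(=O)O[C@@H]3[C@H](O)C(C)(Br)C(=O)OCC[Si](C)(C)C
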